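**Retrosynthetic overview**
1. Target 27 comes from triol 26 by triple angeloylation, and 26 from the bis-silyl macrocycle 25 (germacrane numbering throughout).
2. Ring C (the ten-membered carbocycle) is closed last, at C6–C7, by a new photoredox/chromium intramolecular allylation of seco epoxy aldehyde 24 with its own prenyl C–H. This sets C6 and C7 and creates the isopropenyl group.
3. The seco chain comes from Z-vinyllithium 17 (C10) and aldehyde 16 (C9). C9 is then used as a relay: oxidation, Felkin–Anh reduction, OH-directed threo epoxidation (ring B, the 1,10-oxirane), oxidation to the ketone.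
4. Fragment 1 (C1–C6, C10): Still–Gennari Z-enoate, Brown allylation (C3), OH-directed threo epoxidation (ring A, the 4,5-oxirane), Stork–Zhao Z-vinyl iodide 10.
5. Fragment 2 (C7–C9, C11–C13): (R)-glyceraldehyde acetonide 11 supplies C8. Ring order: A (step 5), B (step 17), C (step 21).

Assumption: germacrane numbering is kept for every intermediate (seco chain C6–C5–C4(C15)–C3–C2–C1–C10(C14)–C9–C8–C7=C11(C12)C13); the SMILES is read as the (1R,3S,4R,5S,6S,7S,8S,10R) tris-angelate with both oxiranes cis-fused (C3/C6 cis and C2/C9 cis); TBS = tert-butyldimethylsilyl.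

**Route**

Step 1
Reactants: 1 (tert-butyldimethylsilyloxy)acetaldehyde
Product: 2 ethyl (Z)-4-(TBS-oxy)-2-methylbut-2-enoate
Conditions: ethyl 2-[bis(2,2,2-trifluoroethoxy)phosphoryl]propanoate, KN(SiMe3)2, 18-crown-6, THF, −78 °C
Reagents that add atoms: ethyl 2-[bis(2,2,2-trifluoroethoxy)phosphoryl]propanoate, CCOC(=O)C(C)P(=O)(OCC(F)(F)F)OCC(F)(F)F
Why: Still–Gennari variant of the Horner–Wadsworth–Emmons olefination, in which the trifluoroethyl phosphonate eliminates from the kinetic adduct and gives the Z-trisubstituted enoate (C3 cis to C6).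

Step 2
Reactants: 2 ethyl (Z)-4-(TBS-oxy)-2-methylbut-2-enoate
Product: 3 (Z)-4-(TBS-oxy)-2-methylbut-2-en-1-ol
Conditions: i-Bu2AlH, CH2Cl2, −78 °C
Reagents that add atoms: none
Why: 1,2-reduction of the enoate by the aluminium hydride (ester to allylic alcohol) leaves the Z-alkene and the silyl ether untouched.

Step 3
Reactants: 3 (Z)-4-(TBS-oxy)-2-methylbut-2-en-1-ol
Product: 4 (Z)-4-(TBS-oxy)-2-methylbut-2-enal
Conditions: MnO2, CH2Cl2, 20 °C
Reagents that add atoms: none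
Why: Allylic oxidation with MnO2 is neutral and selective, so the Z-enal is obtained without isomerisation and is used at once.

Step 4
Reactants: 4 (Z)-4-(TBS-oxy)-2-methylbut-2-enal
Product: 5 (4S,5Z)-7-(TBS-oxy)-5-methylhepta-1,5-dien-4-ol
Conditions: (−)-Ipc2BOMe, CH2=CHCH2MgBr, Et2O, 0 °C; then 4, −78 °C; NaOH, H2O2
Reagents that add atoms: allylmagnesium bromide, C=CC[Mg]Br
Why: Brown asymmetric allylboration through a chair Zimmerman–Traxler transition state, in which the (−)-Ipc2B reagent delivers allyl to the si face of the enal and sets C3 as S.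

Step 5
Reactants: 5 (4S,5Z)-7-(TBS-oxy)-5-methylhepta-1,5-dien-4-ol
Product: 6 (1S)-1-[(2R,3S)-3-(TBS-oxymethyl)-2-methyloxiran-2-yl]but-3-en-1-ol
Conditions: m-CPBA, CH2Cl2, −20 to 0 °C
Reagents that add atoms: m-chloroperoxybenzoic acid, OOC(=O)c1cccc(Cl)c1
Why: Henbest hydroxyl-directed peracid epoxidation, in which A(1,3) strain of the Z-allylic alcohol holds C3–H in the alkene plane so oxygen is delivered syn to OH (threo) and sets C4 and C5 (ring A); the terminal alkene is far slower.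

Step 6
Reactants: 6 (1S)-1-[(2R,3S)-3-(TBS-oxymethyl)-2-methyloxiran-2-yl]but-3-en-1-ol
Product: 7 (1S)-1-(TBS-oxy)-1-[(2S,3S)-3-(TBS-oxymethyl)-2-methyloxiran-2-yl]but-3-ene
Conditions: TBSOTf, 2,6-lutidine, CH2Cl2, −78 °C
Reagents that add atoms: tert-butyldimethylsilyl trifluoromethanesulfonate, CC(C)(C)[Si](C)(C)OS(=O)(=O)C(F)(F)F
Why: Silylation of the hindered secondary alcohol with the silyl triflate and a hindered base at low temperature leaves the oxirane intact.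

Step 7
Reactants: 7 (1S)-1-(TBS-oxy)-1-[(2S,3S)-3-(TBS-oxymethyl)-2-methyloxiran-2-yl]but-3-ene
Product: 9 (3S)-3-(TBS-oxy)-3-[(2S,3S)-3-(TBS-oxymethyl)-2-methyloxiran-2-yl]propanal, via ozonide 8 (not isolated)
Conditions: O3, CH2Cl2, −78 °C; then PPh3
Reagents that add atoms: ozone, [O-][O+]=O
Why: Ozonolysis with reductive work-up cleaves the only alkene to the C1 aldehyde; silyl ethers and the oxirane are inert.

Step 8
Reactants: 9 (3S)-3-(TBS-oxy)-3-[(2S,3S)-3-(TBS-oxymethyl)-2-methyloxiran-2-yl]propanal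
Product: 10 (1S,3Z)-1-(TBS-oxy)-1-[(2S,3S)-3-(TBS-oxymethyl)-2-methyloxiran-2-yl]-4-iodopent-3-ene
Conditions: EtPPh3I, n-BuLi, THF, 20 °C; I2, −78 °C; NaN(SiMe3)2, −20 °C; then 9, −78 °C
Reagents that add atoms: ethyltriphenylphosphonium iodide, CC[P+](c1ccccc1)(c1ccccc1)c1ccccc1.[I-]; iodine, II
Why: Stork–Zhao–Wittig olefination with the non-stabilised α-iodo ylide gives the (Z)-2-iodoalkene (iodine cis to C2), the geometry needed for the cis-fused 1,10-oxirane.

Step 9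
Reactants: 11 (R)-2,2-dimethyl-1,3-dioxolane-4-carbaldehyde
Product: 12 (S)-2,2-dimethyl-4-(2-methylprop-1-en-1-yl)-1,3-dioxolane
Conditions: i-PrPPh3I, n-BuLi, THF, 0 °C; then 11, −78 to 20 °C
Reagents that add atoms: isopropyltriphenylphosphonium iodide, CC(C)[P+](c1ccccc1)(c1ccccc1)c1ccccc1.[I-]
Why: Wittig olefination with the isopropylidene ylide builds the prenyl alkene while C8 comes unchanged from the chiral pool (R becomes S only through the CIP priority change).

Step 10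
Reactants: 12 (S)-2,2-dimethyl-4-(2-methylprop-1-en-1-yl)-1,3-dioxolane
Product: 13 (S)-4-methylpent-3-ene-1,2-diol
Conditions: p-TsOH (cat.), MeOH, 20 °C
Reagents that add atoms: none
Why: Acid-catalysed transacetalisation to methanol removes the acetonide under conditions too mild to ionise the allylic C8–O bond.

Step 11
Reactants: 13 (S)-4-methylpent-3-ene-1,2-diol
Product: 14 (S)-1,2-bis(TBS-oxy)-4-methylpent-3-ene
Conditions: TBSCl, imidazole, DMF, 20 °C
Reagents that add atoms: tert-butyldimethylsilyl chloride, CC(C)(C)[Si](C)(C)Cl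
Why: Standard imidazole-promoted silylation protects both hydroxyls.

Step 12
Reactants: 14 (S)-1,2-bis(TBS-oxy)-4-methylpent-3-ene
Product: 15 (S)-2-(TBS-oxy)-4-methylpent-3-en-1-ol
Conditions: HF·pyridine, pyridine, THF, 0 °C
Reagents that add atoms: none
Why: Buffered fluoride desilylation cleaves the primary silyl ether much faster than the secondary one (steric selection).

Step 13
Reactants: 15 (S)-2-(TBS-oxy)-4-methylpent-3-en-1-ol
Product: 16 (S)-2-(TBS-oxy)-4-methylpent-3-enal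
Conditions: Dess–Martin periodinane, CH2Cl2, 0 °C
Reagents that add atoms: none
Why: Dess–Martin oxidation under neutral conditions gives the α-silyloxy aldehyde without epimerising C8 (its C–H lies in the alkene plane through A(1,3) strain); used crude.

Step 14
Reactants: 10 (1S,3Z)-1-(TBS-oxy)-1-[(2S,3S)-3-(TBS-oxymethyl)-2-methyloxiran-2-yl]-4-iodopent-3-ene; 16 (S)-2-(TBS-oxy)-4-methylpent-3-enal
Product: 18 (3S,4S,5S,8S,1(10)Z)-3,6,8-tris(TBS-oxy)-4,5-epoxy-6,7-secogermacra-1(10),7(11)-dien-9-ol (C9 epimer mixture), via vinyllithium 17 (not isolated)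
Conditions: 10, t-BuLi (2.1 equiv), Et2O, −78 °C; then 16, −78 °C; H2O
Reagents that add atoms: none
Why: Lithium–iodine exchange with retention of alkene geometry and 1,2-addition to the aldehyde form the C9–C10 bond; the C9 ratio does not matter because step 15 converges both epimers.

Step 15
Reactants: 18 (3S,4S,5S,8S,1(10)Z)-3,6,8-tris(TBS-oxy)-4,5-epoxy-6,7-secogermacra-1(10),7(11)-dien-9-ol
Product: 19 (3S,4S,5S,8S,1(10)Z)-3,6,8-tris(TBS-oxy)-4,5-epoxy-6,7-secogermacra-1(10),7(11)-dien-9-one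
Conditions: Dess–Martin periodinane, CH2Cl2, 0 °C
Reagents that add atoms: none
Why: Dess–Martin oxidation converts both C9 epimers into one enone and keeps the Z geometry and C8 intact under neutral conditions.

Step 16
Reactants: 19 (3S,4S,5S,8S,1(10)Z)-3,6,8-tris(TBS-oxy)-4,5-epoxy-6,7-secogermacra-1(10),7(11)-dien-9-one
Product: 20 (3S,4S,5S,8S,9S,1(10)Z)-3,6,8-tris(TBS-oxy)-4,5-epoxy-6,7-secogermacra-1(10),7(11)-dien-9-ol
Conditions: LiBH(s-Bu)3, THF, −78 °C; H2O
Reagents that add atoms: none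
Why: Felkin–Anh (polar) 1,2-reduction, in which the bulky hydride attacks C9 anti to the C8–O bond and gives the 8,9-syn (9S) alcohol; the β-substituted, α-methyl enone is not reduced 1,4.

Step 17
Reactants: 20 (3S,4S,5S,8S,9S,1(10)Z)-3,6,8-tris(TBS-oxy)-4,5-epoxy-6,7-secogermacra-1(10),7(11)-dien-9-ol
Product: 21 (1R,3S,4S,5S,8S,9R,10S)-3,6,8-tris(TBS-oxy)-1,10:4,5-diepoxy-6,7-secogermacr-7(11)-en-9-ol
Conditions: m-CPBA, CH2Cl2, −20 °C
Reagents that add atoms: m-chloroperoxybenzoic acid, OOC(=O)c1cccc(Cl)c1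
Why: Henbest hydroxyl-directed epoxidation, threo-selective because A(1,3) strain with cis C2 holds C9–H in the alkene plane, sets C1 and C10 (ring B); the prenyl alkene, an undirected allylic silyl ether, reacts more slowly.

Step 18
Reactants: 21 (1R,3S,4S,5S,8S,9R,10S)-3,6,8-tris(TBS-oxy)-1,10:4,5-diepoxy-6,7-secogermacr-7(11)-en-9-ol
Product: 22 (1R,3S,4S,5S,8S,10R)-3,6,8-tris(TBS-oxy)-1,10:4,5-diepoxy-6,7-secogermacr-7(11)-en-9-one
Conditions: Dess–Martin periodinane, CH2Cl2, 0 °C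
Reagents that add atoms: none
Why: Dess–Martin oxidation of the relay alcohol gives the α,β-epoxy ketone under neutral conditions that leave C8 and both oxiranes untouched.

Step 19
Reactants: 22 (1R,3S,4S,5S,8S,10R)-3,6,8-tris(TBS-oxy)-1,10:4,5-diepoxy-6,7-secogermacr-7(11)-en-9-one
Product: 23 (1R,3S,4S,5S,8S,10R)-3,8-bis(TBS-oxy)-1,10:4,5-diepoxy-6-hydroxy-6,7-secogermacr-7(11)-en-9-one
Conditions: HF·pyridine, pyridine, THF, 0 °C
Reagents that add atoms: none
Why: Buffered fluoride desilylation removes the primary C6 silyl ether selectively over the two hindered secondary ones.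

Step 20
Reactants: 23 (1R,3S,4S,5S,8S,10R)-3,8-bis(TBS-oxy)-1,10:4,5-diepoxy-6-hydroxy-6,7-secogermacr-7(11)-en-9-one
Product: 24 (1R,3S,4S,5R,8S,10R)-3,8-bis(TBS-oxy)-1,10:4,5-diepoxy-9-oxo-6,7-secogermacr-7(11)-en-6-al
Conditions: Dess–Martin periodinane, CH2Cl2, 0 °C
Reagents that add atoms: none
Why: Dess–Martin oxidation of the primary epoxy alcohol gives the cis-epoxy aldehyde, used at once; the C3 silyl ether prevents lactol formation.

Step 21
Reactants: 24 (1R,3S,4S,5R,8S,10R)-3,8-bis(TBS-oxy)-1,10:4,5-diepoxy-9-oxo-6,7-secogermacr-7(11)-en-6-al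
Product: 25 (1R,3S,4S,5S,6S,7S,8S,10R)-3,8-bis(TBS-oxy)-1,10:4,5-diepoxy-6-hydroxygermacr-11(12)-en-9-one
Conditions: CrCl2 (20 mol %), indane-fused bis(oxazoline) ligand (22 mol %, antipode that directs attack to the si face of C6), 9-mesityl-10-methylacridinium perchlorate (5 mol %), CH2Cl2 (2 mM), 430 nm LEDs, 20 °C
Reagents that add atoms: none
Why: Proposed new method: an intramolecular photoredox/chromium allylation of an aldehyde by a prenyl C–H bond (a formal asymmetric macrocyclic carbonyl-ene reaction); the excited acridinium oxidises the only alkene (C7=C11) to its radical cation, which loses a methyl proton (C8–H lies in the nodal plane through A(1,3) strain and is not lost) to give the allyl radical; divalent chromium–bis(oxazoline) captures it at primary C12, and the allylchromium (trivalent) adds through C7 to the tethered aldehyde in a chair six-membered transition state with C5 and C8 equatorial (anti, 6S,7S) on the si face of C6, which the ligand enforces and the Felkin–Anh/Cornforth bias of the cis-epoxy aldehyde supports; the chromium alkoxide takes up the released proton and the reduced acridine radical returns chromium to the divalent state, so the step is a redox-neutral isomerisation that closes ring C, creates the isopropenyl group and sets C6 and C7; the closest known reactions are the intermolecular acridinium/chiral chromium allylation of aldehydes with simple alkenes and the Nozaki–Hiyama or Pd/Et2Zn macrocyclic allylations of allylic halides.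

Step 22
Reactants: 25 (1R,3S,4S,5S,6S,7S,8S,10R)-3,8-bis(TBS-oxy)-1,10:4,5-diepoxy-6-hydroxygermacr-11(12)-en-9-one
Product: 26 (1R,3S,4R,5S,6S,7S,8S,10R)-1,10:4,5-diepoxy-3,6,8-trihydroxygermacr-11(12)-en-9-one
Conditions: n-Bu4NF, AcOH (1:1), THF, 20 °C
Reagents that add atoms: none
Why: Fluoride-mediated Si–O cleavage buffered with acetic acid removes both silyl ethers without epimerising the C8 acyloin centre or opening the oxiranes.

Step 23
Reactants: 26 (1R,3S,4R,5S,6S,7S,8S,10R)-1,10:4,5-diepoxy-3,6,8-trihydroxygermacr-11(12)-en-9-one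
Product: 27 (1R,3S,4R,5S,6S,7S,8S,10R)-3,6,8-tris(angeloyloxy)-1,10:4,5-diepoxygermacr-11(12)-en-9-one (CNP0154187.1)
Conditions: angelic acid, 2,4,6-trichlorobenzoyl chloride, Et3N, toluene, 20 °C; then 26, 75 °C
Reagents that add atoms: angelic acid ((Z)-2-methylbut-2-enoic acid), C/C=C(/C)C(=O)O
Why: Yamaguchi-type mixed-anhydride esterification without a nucleophilic catalyst, in which the three alcohols attack the less hindered angeloyl carbonyl and no conjugate addition–elimination can isomerise angelate to tiglate; no stereocentre is touched.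

**Compound list**
1 | (tert-butyldimethylsilyloxy)acetaldehyde | O=CCO[Si](C)(C)C(C)(C)C | starting material
2 | ethyl (Z)-4-(TBS-oxy)-2-methylbut-2-enoate | CCOC(=O)/C(C)=C\CO[Si](C)(C)C(C)(C)C | intermediate
3 | (Z)-4-(TBS-oxy)-2-methylbut-2-en-1-ol | OC/C(C)=C\CO[Si](C)(C)C(C)(C)C | intermediate
4 | (Z)-4-(TBS-oxy)-2-methylbut-2-enal | O=C/C(C)=C\CO[Si](C)(C)C(C)(C)C | intermediate
5 | (4S,5Z)-7-(TBS-oxy)-5-methylhepta-1,5-dien-4-ol | CC(C)(C)[Si](C)(C)OC/C=C(/C)[C@@H](O)CC=C | intermediate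
6 | (1S)-1-[(2R,3S)-3-(TBS-oxymethyl)-2-methyloxiran-2-yl]but-3-en-1-ol | CC(C)(C)[Si](C)(C)OC[C@@H]1O[C@]1(C)[C@@H](O)CC=C | intermediate
7 | (1S)-1-(TBS-oxy)-1-[(2S,3S)-3-(TBS-oxymethyl)-2-methyloxiran-2-yl]but-3-ene | CC(C)(C)[Si](C)(C)OC[C@@H]1O[C@]1(C)[C@@H](O[Si](C)(C)C(C)(C)C)CC=C | intermediate
8 | ozonide of 7 (3-substituted 1,2,4-trioxolane, mixture at the trioxolane carbon, not isolated) | CC(C)(C)[Si](C)(C)OC[C@@H]1O[C@]1(C)[C@@H](O[Si](C)(C)C(C)(C)C)CC1OCOO1 | intermediate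
9 | (3S)-3-(TBS-oxy)-3-[(2S,3S)-3-(TBS-oxymethyl)-2-methyloxiran-2-yl]propanal | CC(C)(C)[Si](C)(C)OC[C@@H]1O[C@]1(C)[C@@H](O[Si](C)(C)C(C)(C)C)CC=O | intermediate
10 | (1S,3Z)-1-(TBS-oxy)-1-[(2S,3S)-3-(TBS-oxymethyl)-2-methyloxiran-2-yl]-4-iodopent-3-ene (fragment 1) | CC(C)(C)[Si](C)(C)OC[C@@H]1O[C@]1(C)[C@@H](O[Si](C)(C)C(C)(C)C)C/C=C(/C)I | intermediate
11 | (R)-2,2-dimethyl-1,3-dioxolane-4-carbaldehyde | CC1(C)OC[C@@H](O1)C=O | starting material
12 | (S)-2,2-dimethyl-4-(2-methylprop-1-en-1-yl)-1,3-dioxolane | CC1(C)OC[C@@H](O1)C=C(C)C | intermediate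
13 | (S)-4-methylpent-3-ene-1,2-diol | OC[C@@H](O)C=C(C)C | intermediate
14 | (S)-1,2-bis(TBS-oxy)-4-methylpent-3-ene | CC(C)(C)[Si](C)(C)OC[C@@H](O[Si](C)(C)C(C)(C)C)C=C(C)C | intermediate
15 | (S)-2-(TBS-oxy)-4-methylpent-3-en-1-ol | OC[C@@H](O[Si](C)(C)C(C)(C)C)C=C(C)C | intermediate
16 | (S)-2-(TBS-oxy)-4-methylpent-3-enal (fragment 2) | O=C[C@@H](O[Si](C)(C)C(C)(C)C)C=C(C)C | intermediate
17 | vinyllithium from 10 (lithium in place of iodine, Z retained, not isolated) | CC(C)(C)[Si](C)(C)OC[C@@H]1O[C@]1(C)[C@@H](O[Si](C)(C)C(C)(C)C)C/C=C(/C)[Li] | intermediate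
18 | (3S,4S,5S,8S,1(10)Z)-3,6,8-tris(TBS-oxy)-4,5-epoxy-6,7-secogermacra-1(10),7(11)-dien-9-ol, 9R/9S mixture | CC(C)(C)[Si](C)(C)OC[C@@H]1O[C@]1(C)[C@@H](O[Si](C)(C)C(C)(C)C)C/C=C(/C)C(O)[C@@H](O[Si](C)(C)C(C)(C)C)C=C(C)C | intermediate
19 | (3S,4S,5S,8S,1(10)Z)-3,6,8-tris(TBS-oxy)-4,5-epoxy-6,7-secogermacra-1(10),7(11)-dien-9-one | CC(C)(C)[Si](C)(C)OC[C@@H]1O[C@]1(C)[C@@H](O[Si](C)(C)C(C)(C)C)C/C=C(/C)C(=O)[C@@H](O[Si](C)(C)C(C)(C)C)C=C(C)C | intermediate
20 | (3S,4S,5S,8S,9S,1(10)Z)-3,6,8-tris(TBS-oxy)-4,5-epoxy-6,7-secogermacra-1(10),7(11)-dien-9-ol | CC(C)(C)[Si](C)(C)OC[C@@H]1O[C@]1(C)[C@@H](O[Si](C)(C)C(C)(C)C)C/C=C(/C)[C@H](O)[C@@H](O[Si](C)(C)C(C)(C)C)C=C(C)C | intermediate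
21 | (1R,3S,4S,5S,8S,9R,10S)-3,6,8-tris(TBS-oxy)-1,10:4,5-diepoxy-6,7-secogermacr-7(11)-en-9-ol | CC(C)(C)[Si](C)(C)OC[C@@H]1O[C@]1(C)[C@@H](O[Si](C)(C)C(C)(C)C)C[C@H]1O[C@@]1(C)[C@H](O)[C@@H](O[Si](C)(C)C(C)(C)C)C=C(C)C | intermediate
22 | (1R,3S,4S,5S,8S,10R)-3,6,8-tris(TBS-oxy)-1,10:4,5-diepoxy-6,7-secogermacr-7(11)-en-9-one | CC(C)(C)[Si](C)(C)OC[C@@H]1O[C@]1(C)[C@@H](O[Si](C)(C)C(C)(C)C)C[C@H]1O[C@@]1(C)C(=O)[C@@H](O[Si](C)(C)C(C)(C)C)C=C(C)C | intermediate
23 | (1R,3S,4S,5S,8S,10R)-3,8-bis(TBS-oxy)-1,10:4,5-diepoxy-6-hydroxy-6,7-secogermacr-7(11)-en-9-one | OC[C@@H]1O[C@]1(C)[C@@H](O[Si](C)(C)C(C)(C)C)C[C@H]1O[C@@]1(C)C(=O)[C@@H](O[Si](C)(C)C(C)(C)C)C=C(C)C | intermediate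
24 | (1R,3S,4S,5R,8S,10R)-3,8-bis(TBS-oxy)-1,10:4,5-diepoxy-9-oxo-6,7-secogermacr-7(11)-en-6-al | O=C[C@@H]1O[C@]1(C)[C@@H](O[Si](C)(C)C(C)(C)C)C[C@H]1O[C@@]1(C)C(=O)[C@@H](O[Si](C)(C)C(C)(C)C)C=C(C)C | intermediate
25 | (1R,3S,4S,5S,6S,7S,8S,10R)-3,8-bis(TBS-oxy)-1,10:4,5-diepoxy-6-hydroxygermacr-11(12)-en-9-one | C=C(C)[C@H]1[C@H](O)[C@@H]2O[C@]2(C)[C@@H](O[Si](C)(C)C(C)(C)C)C[C@H]2O[C@@]2(C)C(=O)[C@H]1O[Si](C)(C)C(C)(C)C | intermediate
26 | (1R,3S,4R,5S,6S,7S,8S,10R)-1,10:4,5-diepoxy-3,6,8-trihydroxygermacr-11(12)-en-9-one | C=C(C)[C@H]1[C@H](O)[C@@H]2O[C@]2(C)[C@@H](O)C[C@H]2O[C@@]2(C)C(=O)[C@H]1O | intermediate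
27 | (1R,3S,4R,5S,6S,7S,8S,10R)-3,6,8-tris(angeloyloxy)-1,10:4,5-diepoxygermacr-11(12)-en-9-one (CNP0154187.1) | C=C(C)[C@H]1[C@H](OC(=O)/C(C)=C\C)[C@@H]2O[C@]2(C)[C@@H](OC(=O)/C(C)=C\C)C[C@H]2O[C@@]2(C)C(=O)[C@H]1OC(=O)/C(C)=C\C | target

**Totals and risks**

Total step count: 23. Longest linear sequence: 18 steps (steps 1–8, then 14–23, from compound 1); fragment 2 takes 5 steps (9–13).

The three steps most likely to fail, each with a fallback:

First, step 21, the proposed new macrocyclisation. The alkene may be too electron-poor for oxidation, the α-oxy C8–H or the aldehyde may interfere, or the closure may give the wrong ring size or face. The fallback uses known chemistry, sets out from 22 and comes back at 25. The prenyl group of 22 is functionalised first: catalytic SeO2/t-BuOOH allylic oxidation (E-selective) gives the (E)-12-hydroxy compound F1, and MsCl/LiCl/2,4,6-collidine converts it into the allylic chloride F2. HF·pyridine then frees C6 to give the 12-chloro alcohol F3, and Dess–Martin oxidation gives the 12-chloro aldehyde F4. F4 is cyclised at high dilution with Pd(PPh3)4/Et2Zn: zerovalent palladium ionises the allylic chloride, transmetalation gives the allylzinc, and this adds through the same chair transition state. This umpolung closure is already known for the C6–C7 bond of germacrane rings and gives 25 under substrate control. Stoichiometric CrCl2 (Nozaki–Hiyama allylation) is the second known option if divalent chromium spares the epoxy ketone.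

Second, step 8, the Stork–Zhao olefination, which typically gives moderate yields and a variable Z:E ratio on β-silyloxy aldehydes. The fallback sets out from 9 and comes back at 17. A Corey–Fuchs reaction (CBr4, PPh3, 2,6-lutidine) gives the 1,1-dibromoalkene F5. Trans-selective mono-methylation (MeZnCl, Pd(P(t-Bu)3)2; only the bromine trans to the chain couples) gives the (Z)-vinyl bromide F6. t-BuLi converts F6 into vinyllithium 17, which continues in step 14.

Third, step 23, the triple angeloylation. The three alcohols are hindered, the acyloin is base-sensitive at 75 °C, and angelate can isomerise to tiglate. The fallback sets out from 26 and comes back at 27. The triol is acylated under mild carbodiimide conditions (EDC, DMAP, 0 °C) with 2-[bis(2,2,2-trifluoroethoxy)phosphoryl]propanoic acid to give the tris(phosphonopropanoate) F7. A threefold Still–Gennari olefination with acetaldehyde (KN(SiMe3)2, 18-crown-6, THF, −78 °C) then builds the three (Z)-2-methylbut-2-enoates directly on the core; the phosphonate C–H is far more acidic than C8–H.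

**Further compounds**
F1 | step 21 | (1R,3S,4S,5S,8S,10R,7(11)E)-3,6,8-tris(TBS-oxy)-1,10:4,5-diepoxy-12-hydroxy-6,7-secogermacr-7(11)-en-9-one | CC(C)(C)[Si](C)(C)OC[C@@H]1O[C@]1(C)[C@@H](O[Si](C)(C)C(C)(C)C)C[C@H]1O[C@@]1(C)C(=O)[C@@H](O[Si](C)(C)C(C)(C)C)/C=C(\C)CO
F2 | step 21 | (1R,3S,4S,5S,8S,10R,7(11)E)-3,6,8-tris(TBS-oxy)-12-chloro-1,10:4,5-diepoxy-6,7-secogermacr-7(11)-en-9-one | CC(C)(C)[Si](C)(C)OC[C@@H]1O[C@]1(C)[C@@H](O[Si](C)(C)C(C)(C)C)C[C@H]1O[C@@]1(C)C(=O)[C@@H](O[Si](C)(C)C(C)(C)C)/C=C(\C)CCl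
F3 | step 21 | (1R,3S,4S,5S,8S,10R,7(11)E)-3,8-bis(TBS-oxy)-12-chloro-1,10:4,5-diepoxy-6-hydroxy-6,7-secogermacr-7(11)-en-9-one | OC[C@@H]1O[C@]1(C)[C@@H](O[Si](C)(C)C(C)(C)C)C[C@H]1O[C@@]1(C)C(=O)[C@@H](O[Si](C)(C)C(C)(C)C)/C=C(\C)CCl
F4 | step 21 | (1R,3S,4S,5R,8S,10R,7(11)E)-3,8-bis(TBS-oxy)-12-chloro-1,10:4,5-diepoxy-9-oxo-6,7-secogermacr-7(11)-en-6-al | O=C[C@@H]1O[C@]1(C)[C@@H](O[Si](C)(C)C(C)(C)C)C[C@H]1O[C@@]1(C)C(=O)[C@@H](O[Si](C)(C)C(C)(C)C)/C=C(\C)CCl
F5 | step 8 | (4S)-1,1-dibromo-4-(TBS-oxy)-4-[(2S,3S)-3-(TBS-oxymethyl)-2-methyloxiran-2-yl]but-1-ene | CC(C)(C)[Si](C)(C)OC[C@@H]1O[C@]1(C)[C@@H](O[Si](C)(C)C(C)(C)C)CC=C(Br)Br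
F6 | step 8 | (1S,3Z)-4-bromo-1-(TBS-oxy)-1-[(2S,3S)-3-(TBS-oxymethyl)-2-methyloxiran-2-yl]pent-3-ene | CC(C)(C)[Si](C)(C)OC[C@@H]1O[C@]1(C)[C@@H](O[Si](C)(C)C(C)(C)C)C/C=C(/C)Br
F7 | step 23 | 3,6,8-tris{2-[bis(2,2,2-trifluoroethoxy)phosphoryl]propanoate} of triol 26 (phosphonate α-carbons unspecified) | C=C(C)[C@H]1[C@H](OC(=O)C(C)P(=O)(OCC(F)(F)F)OCC(F)(F)F)[C@@H]2O[C@]2(C)[C@@H](OC(=O)C(C)P(=O)(OCC(F)(F)F)OCC(F)(F)F)C[C@H]2O[C@@]2(C)C(=O)[C@H]1OC(=O)C(C)P(=O)(OCC(F)(F)F)OCC(F)(F)F
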